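**Proposed total synthesis of CNP0394081.0, compound 16, by Diels–Alder construction of the central anisole ring**

Assumption: the target SMILES carries no stereodescriptor, so the hindered C8–C2' biaryl axis is treated as configurationally unspecified and no atroposelective control is attempted.

Numbering used for positions: unit 1 is the acacetin-derived flavone (O1, C2–C8a). Unit 2 is the second chromone, and its ring B is the central anisole numbered C1'–C6' (C1' on C2 of the unit 2 chromone, C2' bonded to C8 of unit 1, methoxy on C4').

## Analysis of the target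

Compound 16 is a C–C linked biflavonoid made of two 5,7-dihydroxy-4H-chromen-4-one systems. Unit 1 is a complete acacetin skeleton with its own 4-methoxyphenyl ring. Unit 2 is a 5,7-dihydroxychromone whose C2 carries the central anisole ring B, which is bonded through C2' to C8 of unit 1 and carries its methoxy group at C4'. The molecule has no stereocentre; the only possible stereogenic element is the C8–C2' axis, flanked by O7, O1 and the unit 2 chromone, and it is left unspecified. The sensitive groups are four phenols (two chelated to the C4 carbonyls) that must end free beside two aryl methyl ethers that must stay, and two pyranone rings that open with hard nucleophiles and can be over-reduced. The difficulty is twofold. The C8–C2' bond joins a doubly ortho-oxygenated, electron-rich carbon to a carbon ortho to a bulky chromone, which is a tri-ortho-substituted biaryl junction. In addition, six oxygen functions must be told apart. The strategy rests on ring B of unit 2. Its 1,2,4-pattern, with the chromone at C1', the aryl link at C2' and oxygen at C4' para to C1', is what a 2-oxygenated buta-1,3-diene gives when it adds across an alkyne spanning C1' and C2'. The carbons C3'–C6' and the C4' oxygen then come from the diene.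

## Retrosynthetic reasoning

Target 16 is traced to its tetrabenzyl ether 15 by cutting the four O–benzyl bonds. Benzyl is chosen because it must be told apart from the two methyl ethers, and its hydrogenolytic removal leaves aryl methyl ethers alone. The forward step only has to cleave four benzylic C–O bonds without reducing the pyranone C2=C3 bonds.

Methyl ether 15 is traced to phenol 14 by cutting the O–CH3 bond at C4'. Phenol 14 has a single free hydroxyl, so the forward O-methylation cannot go astray. It turns the oxygen delivered by the diene into the methoxy group of the target.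

Phenol 14 is traced, through its silyl ether 13, to the cyclohexa-1,4-diene 12 by putting back two hydrogens, one at C3' and one at C6'. This converts the crowded teraryl ring into a non-aromatic ring that a cycloaddition can close. The forward step is a dehydrogenation driven by aromatization.

Diene 12 is cut at C2'–C3' and C1'–C6', which gives the diarylalkyne 10 and 2-(trimethylsilyloxy)buta-1,3-diene 11. These two bonds are chosen over the C8–C2' bond because a biaryl coupling at C8–C2' would have to join two hindered sp2 carbons. Here the crowded junction comes from a linear sp-carbon link, and the ring is closed away from the congestion. The gain is one ring and two C–C bonds in one event. The forward reaction must pair the silyloxy-substituted diene terminus with the alkyne carbon bonded to C8, so that oxygen ends at C4'.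

Alkyne 10 is cut at the C8–C(sp) bond into the 8-iodoflavone 3 and the 2-ethynylchromone 9. A terminal alkyne places almost no steric demand on C8, which is flanked by the 7-benzyloxy group and O1, and the cut separates the two benzopyranone units completely. The forward step is an aryl iodide–alkyne cross-coupling.

Iodide 3 is traced to the dibenzyl ether 2 by cutting C8–I, and 2 to acacetin 1 by cutting two O–benzyl bonds. Unit 1 is therefore used whole. With both O5 and O7 alkylated, electrophilic substitution should go to C8 and not to C6, so the protecting groups also serve as the regiochemical control.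

Alkyne 9 is traced to aldehyde 8 by removing the terminal alkyne carbon (a one-carbon homologation forward), and 8 to the 2-methylchromone 7 by lowering the oxidation level of the C2 substituent. The methyl group of 7 is the vinylogous α-position of the C4 ketone, which is the site an allylic oxidant attacks.

Chromone 7 is cut at O1–C2 and C2–C3, via the β-diketone 6, to the acetophenone 5 and a two-carbon acyl unit. Acetophenone 5 is the 4,6-dibenzyl ether of 2,4,6-trihydroxyacetophenone 4. Ring A of unit 2 is thus used intact with the right oxygen pattern, and the chelated hydroxyl left free in 5 becomes O1.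

## Alternatives that were turned down

Alternative 1: The C8–C2' biaryl bond is cut together with a temporary lactone between O7 and the carbon that later becomes C2 of unit 2. In the forward key step, phloroglucinol A1 and 2-bromo-4-methoxybenzoic acid A2 would be joined by copper-mediated Hurtley arylation in aqueous base. The ortho-carboxylate of A2 would then close onto the neighbouring phenol to give 1,3-dihydroxy-9-methoxybenzo[c]chromen-6-one A3. In its favour, it uses two cheap compounds without protecting groups, the symmetry of A1 removes any regiochemical question, and the carboxylate of A2 delivers the copper to the ortho position. The lactone also masks O7 and holds the future C2 at the right oxidation level. For the cost and ease of making the hindered aryl–aryl bond it is stronger than the chosen route. Against it, A3 contains neither benzopyranone. Both pyranone rings and the second ring A would have to be built linearly on a polyphenolic, oxidizable core, with C-acylation of the trioxygenated ring and opening of a hindered, conjugated lactone by a ketone enolate that competes with re-closure. The step count after A3 is clearly higher, and its uncertain steps fall late. The chosen strategy instead uses acacetin 1 as a finished unit 1 and brings in the unit 2 chromone complete, so that only ring B remains to be made.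

Alternative 2: The C1'–C2 bond of unit 2 is cut by C–H carbonylation, after a biaryl coupling has made 8-(3-methoxyphenyl)acacetin A4. In the forward key step the 7-hydroxyl of A4 would direct divalent palladium to the C–H para to the methoxy group. Carbonyl insertion and C–O bond formation would close the flavone-fused benzo[c]chromen-6-one lactone A5, with a copper oxidant returning zerovalent palladium to the divalent state. In its favour, unit 1 stays intact as in the chosen route. Both the directing group and the electronic preference of the anisole point to the correct C–H, and A5 should be reachable from 1 in about as many steps as alkyne 10, or fewer. On that count it is at least as strong. Against it, A4 needs an aryl–aryl coupling at the hindered C8, which is the very bond formation the chosen route avoids. The chelating 5-hydroxy-4-keto unit can hold back the palladium. The end game must also open the hindered lactone A5 with a ketone enolate carrying ring A of unit 2 and then close the second pyranone, all in the presence of a base-sensitive flavone. Those steps are the least predictable and come last. The chosen strategy places its one uncertain step on material whose two benzopyranones are already complete and protected.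

Alternative 3: Ring A of unit 2 is cut as in polyketide biosynthesis. The substrate of the forward key step is the triketo ester methyl (8E)-9-aryl-3,5,7-trioxonon-8-enoate A6, whose aryl group is the benzylated unit 1 attached to the anisole. With alkoxide base, the methylene of A6 flanked by the C5 and C7 ketones would add to the ester carbonyl, and enolization would give the 2',4',6'-trihydroxychalcone A7, which would then be closed oxidatively to the flavone. In its favour, it forms the trioxygenated ring with all three hydroxyls free and needs no protecting groups on unit 2, and the closure of A7 to the flavone is dependable. Against it, A6 has four electrophilic carbonyls, three acidic methylenes and an enone. Without an enzyme, aldol closure in the other sense, O-cyclization to pyranones and Michael addition to the enone all compete with the wanted Claisen mode. A6 is itself hard to assemble, and it still needs the hindered biaryl bond first. The step count is no shorter, and several steps carry high risk. The chosen strategy buys ring A of unit 2 ready-made as 4 and forms only C–C bonds of well-defined polarity.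

Key step: step 8

## Route

Step 1
Reactants: 1 acacetin [5,7-dihydroxy-2-(4-methoxyphenyl)-4H-chromen-4-one]
Product: 2 5,7-bis(benzyloxy)-2-(4-methoxyphenyl)-4H-chromen-4-one
Conditions: BnBr (3 equiv), K2CO3, Bu4NI (cat.), DMF, 80 °C
Reagents that add atoms: benzyl bromide, BrCc1ccccc1
Why: Williamson etherification; the 7-hydroxyl reacts readily and the chelated 5-hydroxyl follows with excess halide and heat, as is usual for 5,7-dihydroxyflavones, and alkylating both oxygens is what later steers iodination to C8.

Step 2
Reactants: 2 5,7-bis(benzyloxy)-2-(4-methoxyphenyl)-4H-chromen-4-one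
Product: 3 5,7-bis(benzyloxy)-8-iodo-2-(4-methoxyphenyl)-4H-chromen-4-one
Conditions: NIS (1.1 equiv), TFA (0.3 equiv), MeCN, 0 °C to rt, dark
Reagents that add atoms: N-iodosuccinimide, O=C1CCC(=O)N1I
Why: Electrophilic aromatic iodination of the trioxygenated ring A; in 5,7-dialkoxyflavones C8 (between O7 and O1) is the reactive site, C6 is buttressed between two benzyloxy groups, and the anisyl ring and C3 are deactivated by conjugation with the pyranone carbonyl.

Step 3
Reactants: 4 2,4,6-trihydroxyacetophenone
Product: 5 1-[2,4-bis(benzyloxy)-6-hydroxyphenyl]ethan-1-one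
Conditions: BnBr (2.2 equiv), K2CO3, DMF, rt
Reagents that add atoms: benzyl bromide, BrCc1ccccc1
Why: Williamson etherification limited to two equivalents; the hydroxyl hydrogen-bonded to the acetyl carbonyl is the least nucleophilic and should stay free, which is needed because it becomes the ring oxygen O1 of unit 2.

Step 4
Reactants: 5 1-[2,4-bis(benzyloxy)-6-hydroxyphenyl]ethan-1-one
Product: 7 5,7-bis(benzyloxy)-2-methyl-4H-chromen-4-one, via β-diketone 6 (not isolated)
Conditions: NaH (5 equiv), EtOAc (excess), THF, reflux; then conc. HCl (cat.), MeOH, 50 °C
Reagents that add atoms: ethyl acetate, CCOC(C)=O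
Why: Crossed Claisen condensation of the ketone enolate (as the phenoxide dianion) with ethyl acetate gives the 1-aryl-butane-1,3-dione 6, and acid-catalysed attack of the phenol on the distal carbonyl with loss of water closes the pyranone; this is the standard 2-methylchromone synthesis and the catalytic acid is too mild to cleave the benzyl ethers.

Step 5
Reactants: 7 5,7-bis(benzyloxy)-2-methyl-4H-chromen-4-one
Product: 8 5,7-bis(benzyloxy)-4-oxo-4H-chromene-2-carbaldehyde
Conditions: SeO2 (2 equiv), 1,4-dioxane, reflux
Reagents that add atoms: selenium dioxide, O=[Se]=O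
Why: Riley oxidation; the C2 methyl is the vinylogous α-position of the C4 ketone, so ene reaction with SeO2, [2,3]-shift and collapse of the selenite ester should give the aldehyde, a transformation known for 2-methylchromones, and the product has no further activated C–H.

Step 6
Reactants: 8 5,7-bis(benzyloxy)-4-oxo-4H-chromene-2-carbaldehyde
Product: 9 5,7-bis(benzyloxy)-2-ethynyl-4H-chromen-4-one
Conditions: dimethyl (1-diazo-2-oxopropyl)phosphonate (1.3 equiv), K2CO3, MeOH–THF, 0 °C to rt
Reagents that add atoms: dimethyl (1-diazo-2-oxopropyl)phosphonate, COP(=O)(OC)C(=[N+]=[N-])C(C)=O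
Why: Seyferth–Gilbert homologation in the Ohira–Bestmann form; methanolysis of the acetyl group frees the diazomethylphosphonate anion, which adds to the non-enolizable aldehyde, and loss of phosphate and N2 with 1,2-hydrogen shift of the alkylidene carbene should give the terminal alkyne under conditions mild enough for the pyranone.

Step 7
Reactants: 3 5,7-bis(benzyloxy)-8-iodo-2-(4-methoxyphenyl)-4H-chromen-4-one; 9 5,7-bis(benzyloxy)-2-ethynyl-4H-chromen-4-one
Product: 10 5,7-bis(benzyloxy)-8-{[5,7-bis(benzyloxy)-4-oxo-4H-chromen-2-yl]ethynyl}-2-(4-methoxyphenyl)-4H-chromen-4-one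
Conditions: PdCl2(PPh3)2 (5 mol %), CuI (10 mol %), Et3N, DMF, 60 °C, degassed, slow addition of 9
Reagents that add atoms: none
Why: Sonogashira coupling; oxidative addition of zerovalent palladium into the C8–I bond, transmetalation from the copper acetylide of 9 and reductive elimination form the C8–C(sp) bond, the iodide offsets the two ortho substituents, and a tertiary amine avoids conjugate addition to the acceptor alkyne.

Step 8
Reactants: 10 5,7-bis(benzyloxy)-8-{[5,7-bis(benzyloxy)-4-oxo-4H-chromen-2-yl]ethynyl}-2-(4-methoxyphenyl)-4H-chromen-4-one; 11 2-(trimethylsilyloxy)buta-1,3-diene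
Product: 12 5,7-bis(benzyloxy)-8-{2-[5,7-bis(benzyloxy)-4-oxo-4H-chromen-2-yl]-5-(trimethylsilyloxy)cyclohexa-1,4-dien-1-yl}-2-(4-methoxyphenyl)-4H-chromen-4-one
Conditions: 11 (10 equiv), BHT (cat.), o-xylene, 160 °C, base-washed sealed tube, Ar; volatiles removed, crude used directly
Reagents that add atoms: none
Why: This is a thermal normal-electron-demand Diels–Alder reaction in which the diene HOMO, raised by the silyloxy group, has its largest coefficient at the CH2 terminus attached to the silyloxy-bearing carbon, while the alkyne LUMO is largest at the carbon bonded to C8 of unit 1, because C2 of the unit 2 chromone is the carbonyl-carbon equivalent of the vinylogous ester O1–C2=C3–C4=O and the alkyne is therefore a vinylogous aryl alkynoate (an enynone) whose remote carbon is the acceptor terminus. The closest known reaction type is the cycloaddition of 2-silyloxybuta-1,3-dienes with arylpropiolates and ynones to 1-silyloxycyclohexa-1,4-dienes that are then dehydrogenated to phenol derivatives. Ring B of unit 2 closes as a six-membered carbocycle in one intermolecular suprafacial [4+2] event that forms C2'–C3' and C1'–C6' together, the former bond being the more advanced in an asynchronous transition state. No stereocentre is created, since the new ring of 12 holds only sp2 carbons and two CH2 groups. The step needs regioselectivity, silyloxy at C4' para to C1', and the pairing of the nucleophilic diene terminus with the electrophilic alkyne carbon secures it; both diene termini are CH2 groups, so the bulk of the C8 aryl group does not oppose this orientation, although its donor character lowers the reactivity without reversing the polarization. The step also needs chemoselectivity for the alkyne over the two pyranone C2=C3 bonds, which are trisubstituted vinylogous-ester alkenes of low dienophilicity. Excess volatile diene, a radical inhibitor and base-washed glass counter diene oligomerization and silyl loss at the temperature that this moderately activated, hindered diarylalkyne is expected to need.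

Step 9
Reactants: 12 5,7-bis(benzyloxy)-8-{2-[5,7-bis(benzyloxy)-4-oxo-4H-chromen-2-yl]-5-(trimethylsilyloxy)cyclohexa-1,4-dien-1-yl}-2-(4-methoxyphenyl)-4H-chromen-4-one
Product: 14 5,7-bis(benzyloxy)-8-{2-[5,7-bis(benzyloxy)-4-oxo-4H-chromen-2-yl]-5-hydroxyphenyl}-2-(4-methoxyphenyl)-4H-chromen-4-one, via aryl trimethylsilyl ether 13 (not isolated)
Conditions: DDQ (1.3 equiv), toluene, rt; then 1 M HCl, THF, rt
Reagents that add atoms: none
Why: Quinone dehydrogenation of a cyclohexa-1,4-diene; hydride abstraction from the doubly allylic C6' gives a cation stabilized by the silyloxy group and proton loss from C3' gives the arene 13, whose aryl silyl ether is cleaved by dilute acid; a portion of 12 that had already hydrolysed to the cyclohexenone should reach the same phenol through its dienol, and benzyl ethers are stable to DDQ at room temperature.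

Step 10
Reactants: 14 5,7-bis(benzyloxy)-8-{2-[5,7-bis(benzyloxy)-4-oxo-4H-chromen-2-yl]-5-hydroxyphenyl}-2-(4-methoxyphenyl)-4H-chromen-4-one
Product: 15 5,7-bis(benzyloxy)-8-{2-[5,7-bis(benzyloxy)-4-oxo-4H-chromen-2-yl]-5-methoxyphenyl}-2-(4-methoxyphenyl)-4H-chromen-4-one
Conditions: MeI (3 equiv), K2CO3, DMF, rt
Reagents that add atoms: iodomethane, CI
Why: Williamson O-methylation of the only free phenol in the molecule; all other hydroxyls are benzylated, so the methyl group can only go to the C4' oxygen.

Step 11
Reactants: 15 5,7-bis(benzyloxy)-8-{2-[5,7-bis(benzyloxy)-4-oxo-4H-chromen-2-yl]-5-methoxyphenyl}-2-(4-methoxyphenyl)-4H-chromen-4-one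
Product: 16 8-[2-(5,7-dihydroxy-4-oxo-4H-chromen-2-yl)-5-methoxyphenyl]-5,7-dihydroxy-2-(4-methoxyphenyl)-4H-chromen-4-one (CNP0394081.0)
Conditions: H2 (1 atm), 10% Pd/C, THF–MeOH, rt
Reagents that add atoms: none
Why: Catalytic hydrogenolysis of four benzylic C–O bonds; aryl methyl ethers are inert and the C2=C3 bonds of 2-arylchromones are reduced much more slowly, so stopping at complete debenzylation should give the target.

## Compound list

1 | acacetin, 5,7-dihydroxy-2-(4-methoxyphenyl)-4H-chromen-4-one | COc1ccc(-c2cc(=O)c3c(O)cc(O)cc3o2)cc1 | starting material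
2 | 5,7-bis(benzyloxy)-2-(4-methoxyphenyl)-4H-chromen-4-one | COc1ccc(-c2cc(=O)c3c(OCc4ccccc4)cc(OCc4ccccc4)cc3o2)cc1 | intermediate
3 | 5,7-bis(benzyloxy)-8-iodo-2-(4-methoxyphenyl)-4H-chromen-4-one | COc1ccc(-c2cc(=O)c3c(OCc4ccccc4)cc(OCc4ccccc4)c(I)c3o2)cc1 | intermediate
4 | 2,4,6-trihydroxyacetophenone | CC(=O)c1c(O)cc(O)cc1O | starting material
5 | 1-[2,4-bis(benzyloxy)-6-hydroxyphenyl]ethan-1-one | CC(=O)c1c(O)cc(OCc2ccccc2)cc1OCc1ccccc1 | intermediate
6 | 1-[2,4-bis(benzyloxy)-6-hydroxyphenyl]butane-1,3-dione | CC(=O)CC(=O)c1c(O)cc(OCc2ccccc2)cc1OCc1ccccc1 | intermediate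
7 | 5,7-bis(benzyloxy)-2-methyl-4H-chromen-4-one | Cc1cc(=O)c2c(OCc3ccccc3)cc(OCc3ccccc3)cc2o1 | intermediate
8 | 5,7-bis(benzyloxy)-4-oxo-4H-chromene-2-carbaldehyde | O=Cc1cc(=O)c2c(OCc3ccccc3)cc(OCc3ccccc3)cc2o1 | intermediate
9 | 5,7-bis(benzyloxy)-2-ethynyl-4H-chromen-4-one | C#Cc1cc(=O)c2c(OCc3ccccc3)cc(OCc3ccccc3)cc2o1 | intermediate
10 | 5,7-bis(benzyloxy)-8-{[5,7-bis(benzyloxy)-4-oxo-4H-chromen-2-yl]ethynyl}-2-(4-methoxyphenyl)-4H-chromen-4-one | COc1ccc(-c2cc(=O)c3c(OCc6ccccc6)cc(OCc6ccccc6)c(C#Cc4cc(=O)c5c(OCc6ccccc6)cc(OCc6ccccc6)cc5o4)c3o2)cc1 | intermediate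
11 | 2-(trimethylsilyloxy)buta-1,3-diene | C=CC(=C)O[Si](C)(C)C | starting material
12 | 5,7-bis(benzyloxy)-8-{2-[5,7-bis(benzyloxy)-4-oxo-4H-chromen-2-yl]-5-(trimethylsilyloxy)cyclohexa-1,4-dien-1-yl}-2-(4-methoxyphenyl)-4H-chromen-4-one | COc1ccc(-c2cc(=O)c3c(OCc6ccccc6)cc(OCc6ccccc6)c(C4=C(c7cc(=O)c8c(OCc6ccccc6)cc(OCc6ccccc6)cc8o7)CC=C(O[Si](C)(C)C)C4)c3o2)cc1 | intermediate
13 | 5,7-bis(benzyloxy)-8-{2-[5,7-bis(benzyloxy)-4-oxo-4H-chromen-2-yl]-5-(trimethylsilyloxy)phenyl}-2-(4-methoxyphenyl)-4H-chromen-4-one | COc1ccc(-c2cc(=O)c3c(OCc6ccccc6)cc(OCc6ccccc6)c(-c4cc(O[Si](C)(C)C)ccc4-c7cc(=O)c8c(OCc6ccccc6)cc(OCc6ccccc6)cc8o7)c3o2)cc1 | intermediate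
14 | 5,7-bis(benzyloxy)-8-{2-[5,7-bis(benzyloxy)-4-oxo-4H-chromen-2-yl]-5-hydroxyphenyl}-2-(4-methoxyphenyl)-4H-chromen-4-one | COc1ccc(-c2cc(=O)c3c(OCc6ccccc6)cc(OCc6ccccc6)c(-c4cc(O)ccc4-c7cc(=O)c8c(OCc6ccccc6)cc(OCc6ccccc6)cc8o7)c3o2)cc1 | intermediate
15 | 5,7-bis(benzyloxy)-8-{2-[5,7-bis(benzyloxy)-4-oxo-4H-chromen-2-yl]-5-methoxyphenyl}-2-(4-methoxyphenyl)-4H-chromen-4-one | COc1ccc(-c2cc(=O)c3c(OCc6ccccc6)cc(OCc6ccccc6)c(-c4cc(OC)ccc4-c7cc(=O)c8c(OCc6ccccc6)cc(OCc6ccccc6)cc8o7)c3o2)cc1 | intermediate
16 | 8-[2-(5,7-dihydroxy-4-oxo-4H-chromen-2-yl)-5-methoxyphenyl]-5,7-dihydroxy-2-(4-methoxyphenyl)-4H-chromen-4-one (CNP0394081.0) | COc1ccc(-c2cc(=O)c3c(O)cc(O)c(-c4cc(OC)ccc4-c4cc(=O)c5c(O)cc(O)cc5o4)c3o2)cc1 | target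

## Step count and least certain steps

Total step count: 11. Longest linear sequence: 9 steps (4 → 5 → 7 → 8 → 9 → 10 → 12 → 14 → 15 → 16); the acacetin branch (1 → 2 → 3) joins at step 7.

Step 8 (key step). The most likely failure is insufficient dienophile reactivity. The alkyne is a hindered diarylalkyne activated only through a vinylogous ester, so thermal oligomerization and desilylation of the diene may outrun the cycloaddition. A second possibility is erosion of regioselectivity, because the electron-rich aryl group on the acceptor carbon partly offsets the polarization. Fallback: alkyne 10 would be heated in toluene with the more electron-rich trans-1-methoxy-3-(trimethylsilyloxy)buta-1,3-diene, whose CH2 terminus is more nucleophilic and enforces the same orientation more strongly. This should give the racemic adduct 5,7-bis(benzyloxy)-8-{2-[5,7-bis(benzyloxy)-4-oxo-4H-chromen-2-yl]-3-methoxy-5-(trimethylsilyloxy)cyclohexa-1,4-dien-1-yl}-2-(4-methoxyphenyl)-4H-chromen-4-one F1, in which the methoxy group sits on C6' and the silyloxy group on C4'. Dilute acid would then remove the silyl group of F1 and eliminate methanol, so that the resulting dienone tautomerizes to the phenol without an oxidant, and the route is rejoined at phenol 14.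

Step 7. The most likely failure is slow oxidative addition at the electron-rich, doubly ortho-substituted C8–I bond, during which the acceptor alkyne is consumed by copper-mediated homocoupling or by amine addition. Fallback: alkyne 9 would be stannylated with tributyltin methoxide to 5,7-bis(benzyloxy)-2-[(tributylstannyl)ethynyl]-4H-chromen-4-one F2. Stannane F2 would be joined to iodide 3 by Stille coupling with Pd(PPh3)4 in toluene at 90 °C, with no copper and no amine, and the route is rejoined at alkyne 10.

Step 6. The most likely failure is conjugate addition of methanol or methoxide to the product, whose terminal alkyne carbon is the δ-position of a vinylogous acceptor, or attack at C2 with opening of the pyranone ring. Fallback: aldehyde 8 would be converted by Ramirez olefination (CBr4, PPh3, CH2Cl2, 0 °C) to 5,7-bis(benzyloxy)-2-(2,2-dibromoethenyl)-4H-chromen-4-one F3. Hydrodebromination of F3 with Bu3SnH and Pd(PPh3)4 would remove the less hindered bromine to give 5,7-bis(benzyloxy)-2-[(Z)-2-bromoethenyl]-4H-chromen-4-one F4. Anti-elimination of hydrogen bromide from F4 with DBU in THF, an aprotic and alkoxide-free medium, would then return to alkyne 9.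

Step 2. The most likely failure is incomplete regiocontrol, with iodination at C6 (or at C3) beside C8, and isomers that are hard to separate at the flavone stage. Fallback: acetophenone 5 would be iodinated with N-iodosuccinimide ortho to its free, chelated phenol to give 1-[4,6-bis(benzyloxy)-2-hydroxy-3-iodophenyl]ethan-1-one F5. Claisen–Schmidt condensation of F5 with 4-methoxybenzaldehyde (KOH, EtOH) would give (2E)-1-[4,6-bis(benzyloxy)-2-hydroxy-3-iodophenyl]-3-(4-methoxyphenyl)prop-2-en-1-one F6. Oxidative cyclization of chalcone F6 with catalytic iodine in DMSO at 120 °C closes the pyranone through the phenol oxygen next to the iodine, which fixes the halogen at C8 by construction and returns to iodide 3.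

## Further compounds

F1 | step 8 | 5,7-bis(benzyloxy)-8-{2-[5,7-bis(benzyloxy)-4-oxo-4H-chromen-2-yl]-3-methoxy-5-(trimethylsilyloxy)cyclohexa-1,4-dien-1-yl}-2-(4-methoxyphenyl)-4H-chromen-4-one (racemic) | COc1ccc(-c2cc(=O)c3c(OCc6ccccc6)cc(OCc6ccccc6)c(C4=C(c7cc(=O)c8c(OCc6ccccc6)cc(OCc6ccccc6)cc8o7)C(OC)C=C(O[Si](C)(C)C)C4)c3o2)cc1
F2 | step 7 | 5,7-bis(benzyloxy)-2-[(tributylstannyl)ethynyl]-4H-chromen-4-one | CCCC[Sn](CCCC)(CCCC)C#Cc1cc(=O)c2c(OCc3ccccc3)cc(OCc3ccccc3)cc2o1
F3 | step 6 | 5,7-bis(benzyloxy)-2-(2,2-dibromoethenyl)-4H-chromen-4-one | BrC(Br)=Cc1cc(=O)c2c(OCc3ccccc3)cc(OCc3ccccc3)cc2o1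
F4 | step 6 | 5,7-bis(benzyloxy)-2-[(Z)-2-bromoethenyl]-4H-chromen-4-one | Br/C=C\c1cc(=O)c2c(OCc3ccccc3)cc(OCc3ccccc3)cc2o1
F5 | step 2 | 1-[4,6-bis(benzyloxy)-2-hydroxy-3-iodophenyl]ethan-1-one | CC(=O)c1c(O)c(I)c(OCc2ccccc2)cc1OCc1ccccc1
F6 | step 2 | (2E)-1-[4,6-bis(benzyloxy)-2-hydroxy-3-iodophenyl]-3-(4-methoxyphenyl)prop-2-en-1-one | COc1ccc(/C=C/C(=O)c2c(O)c(I)c(OCc3ccccc3)cc2OCc2ccccc2)cc1
A1 | alternative 1 | phloroglucinol | Oc1cc(O)cc(O)c1
A2 | alternative 1 | 2-bromo-4-methoxybenzoic acid | COc1ccc(C(=O)O)c(Br)c1
A3 | alternative 1 | 1,3-dihydroxy-9-methoxybenzo[c]chromen-6-one | O=c1oc2cc(O)cc(O)c2c2cc(OC)ccc12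
A4 | alternative 2 | 8-(3-methoxyphenyl)acacetin, 5,7-dihydroxy-8-(3-methoxyphenyl)-2-(4-methoxyphenyl)-4H-chromen-4-one | COc1ccc(-c2cc(=O)c3c(O)cc(O)c(-c4cccc(OC)c4)c3o2)cc1
A5 | alternative 2 | flavone-fused benzo[c]chromen-6-one lactone | COc1ccc(-c2cc(=O)c3c(O)cc4oc(=O)c5ccc(OC)cc5c4c3o2)cc1
A6 | alternative 3 | methyl (8E)-9-{2-[5,7-bis(benzyloxy)-2-(4-methoxyphenyl)-4-oxo-4H-chromen-8-yl]-4-methoxyphenyl}-3,5,7-trioxonon-8-enoate | COC(=O)CC(=O)CC(=O)CC(=O)/C=C/c1ccc(OC)cc1-c1c(OCc2ccccc2)cc(OCc2ccccc2)c2c(=O)cc(-c3ccc(OC)cc3)oc12
A7 | alternative 3 | 2',4',6'-trihydroxychalcone carrying the benzylated unit 1 | O=C(/C=C/c1ccc(OC)cc1-c1c(OCc2ccccc2)cc(OCc2ccccc2)c2c(=O)cc(-c3ccc(OC)cc3)oc12)c1c(O)cc(O)cc1O
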